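**Plan**

- Remark: octacosanolide is the 29-membered lactone of 28-hydroxyoctacosanoic acid, numbered here as the acid (C1 = carbonyl carbon, C28 = the CH2 on the ring oxygen).
- Retrosynthesis: C12–C13 and C14–C15 are first raised to triple bonds. The C13–C14 bond, now the central single bond of a 1,3-diyne, is then cut to give an open α,ω-diyne ester. The ester C1–O bond is cut last, into tridec-12-ynoic acid and pentadec-14-yn-1-ol.
- Forward: the acid comes from 11-bromoundecanoic acid and lithium acetylide (C11–C12 bond). The alcohol comes from prop-2-yn-1-ol and 1-bromododecane (C25–C26 bond), followed by an alkyne zipper. The fragments are esterified, the only ring is closed by copper-mediated oxidative coupling of the terminal alkyne carbons C13 and C14, and the diyne is hydrogenated.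
- Enabling feature: C13–C14 lies in the unfunctionalised methylene belt opposite the O–C1(=O) unit and is flanked by CH2 groups (C12, C15). Both ends can therefore be terminal alkynes of the same polarity, and the 29-membered ring holds the linear C11–C16 rod without strain. Hydrogenation removes the helper unsaturation without trace.
- Stereochemistry: the target has no stereocentre and keeps no double bond, so none has to be set.

Key step: step 5

**Step 1**
Reactants: 1 11-bromoundecanoic acid; 2 lithium acetylide–ethylenediamine complex
Product: 3 tridec-12-ynoic acid
Conditions: LiC≡CH·H2NCH2CH2NH2 (3 equiv), DMSO, 10 °C to rt; then 1 M HCl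
Reagents that add atoms: lithium acetylide–ethylenediamine complex (compound 2), [Li+].[C-]#C.NCCN
Why: Acetylide alkylation (SN2) at the primary bromide in DMSO should proceed cleanly, because the carboxylate formed by the first equivalent of base is inert to the nucleophile.

**Step 2**
Reactants: 4 prop-2-yn-1-ol; 5 1-bromododecane
Product: 6 pentadec-2-yn-1-ol
Conditions: LiNH2 (2.2 equiv), liq. NH3/THF, −33 °C; then 5 in THF, −33 °C to rt; NH4Cl quench
Reagents that add atoms: none
Why: In the dianion of prop-2-yn-1-ol the acetylide carbon is far more nucleophilic than the lithium alkoxide, so SN2 C-alkylation by the primary bromide (acetylide alkylation) should dominate.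

**Step 3**
Reactants: 6 pentadec-2-yn-1-ol
Product: 7 pentadec-14-yn-1-ol
Conditions: KH (5 equiv), H2N(CH2)3NH2, rt; then 6, 0 °C to rt; H2O quench
Reagents that add atoms: none
Why: In the alkyne zipper reaction, potassium 3-aminopropylamide walks the triple bond along the chain by propargyl–allenyl proton shifts, and irreversible formation of the terminal potassium acetylide should trap it at C14–C15.

**Step 4**
Reactants: 3 tridec-12-ynoic acid; 7 pentadec-14-yn-1-ol
Product: 8 pentadec-14-yn-1-yl tridec-12-ynoate
Conditions: DCC (1.1 equiv), DMAP (0.1 equiv), CH2Cl2, 0 °C to rt
Reagents that add atoms: none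
Why: Steglich esterification of a primary alcohol with an unhindered acid is mild and neutral and leaves both terminal alkynes untouched.

**Step 5**
Reactants: 8 pentadec-14-yn-1-yl tridec-12-ynoate
Product: 9 oxacyclononacosa-13,15-diyn-2-one (octacosa-12,14-diyn-28-olide)
Conditions: Cu(OAc)2 (10 equiv), pyridine/Et2O (3:1), 40 °C, N2; 8 added by syringe pump over 20 h (final concentration about 1 mM)
Reagents that add atoms: none
Why: Pyridine-assisted deprotonation turns both terminal C–H groups (C13–H and C14–H) into acetylides bound to divalent copper, and two such acetylides collapse in a dinuclear complex with C(sp)–C(sp) bond formation while each copper leaves as monovalent CuOAc, so two carbons of the same nucleophilic polarity are joined by oxidation. The closest known reaction type is the Eglinton variant of the Glaser coupling under high dilution, the established way from open-chain α,ω-diynes to cyclic 1,3-diynes and diyne macrolactones. The single ring is closed end-to-end as a 29-membered macrocycle between two sp carbons; at this size the linear C11–C16 rod is held without strain and no Baldwin-type constraint applies. No stereocentre is formed. The selectivity needed is ring closure over intermolecular coupling (linear oligomers, cyclic dimer); slow addition into excess Cu(OAc)2 keeps the stationary concentration of 8 very low, and both reacting ends are the same functional group, so no cross-selectivity between them is required. The ester is inert to Cu(OAc)2 and pyridine in the absence of alcohols, which is why Et2O and not MeOH is the co-solvent.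

**Step 6**
Reactants: 9 oxacyclononacosa-13,15-diyn-2-one
Product: 10 octacosanolide
Conditions: H2 (3 bar), 10% Pd/C, EtOAc/THF, rt
Reagents that add atoms: none
Why: Heterogeneous catalytic hydrogenation should saturate the conjugated diyne completely (four equivalents of H2), and the lactone, whose C–O bond is neither allylic nor benzylic, is not cleaved.

**Compound list**

1 | 11-bromoundecanoic acid | OC(=O)CCCCCCCCCCBr | starting material
2 | lithium acetylide–ethylenediamine complex | [Li+].[C-]#C.NCCN | starting material
3 | tridec-12-ynoic acid | OC(=O)CCCCCCCCCCC#C | intermediate
4 | prop-2-yn-1-ol (propargyl alcohol) | OCC#C | starting material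
5 | 1-bromododecane | CCCCCCCCCCCCBr | starting material
6 | pentadec-2-yn-1-ol | OCC#CCCCCCCCCCCCC | intermediate
7 | pentadec-14-yn-1-ol | OCCCCCCCCCCCCCC#C | intermediate
8 | pentadec-14-yn-1-yl tridec-12-ynoate | C#CCCCCCCCCCCC(=O)OCCCCCCCCCCCCCC#C | intermediate
9 | oxacyclononacosa-13,15-diyn-2-one (octacosa-12,14-diyn-28-olide) | O=C1CCCCCCCCCCC#CC#CCCCCCCCCCCCCCO1 | intermediate
10 | octacosanolide (oxacyclononacosan-2-one) | O=C1CCCCCCCCCCCCCCCCCCCCCCCCCCCO1 | target

**Step count**

Total steps: 6. Longest linear sequence: 5 steps (steps 2, 3, 4, 5, 6).

**Steps most likely to fail**

1. Step 5. Intermolecular oxidative coupling may outrun ring closure during the long addition, giving linear oligomers and the cyclic dimer. The fallback reverses the order of events: the C13–C14 bond is made between two molecules and the ring is closed at the ester bond. It sets out from compounds 3 and 7 and comes back to the route at compound 10. Compound 7 is brominated at the alkyne terminus (NBS, catalytic AgNO3, acetone, rt) to 15-bromopentadec-14-yn-1-ol F1. Cadiot–Chodkiewicz cross-coupling of F1 with 3 (catalytic CuCl, NH2OH·HCl, aqueous EtNH2, MeOH/THF, 0 °C) should give 28-hydroxyoctacosa-12,14-diynoic acid F2. Hydrogenation (H2, 10% Pd/C, THF) should give 28-hydroxyoctacosanoic acid F3. Yamaguchi macrolactonisation of F3 (2,4,6-trichlorobenzoyl chloride, Et3N, THF; then slow addition to DMAP in toluene at reflux under high dilution) should give 10.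

2. Step 3. Migration of the triple bond may stall at internal positions if the amide base is partly quenched, leaving alkyne isomers that are hard to separate from 7. The fallback installs the terminal alkyne directly by substitution. It sets out from compound 2 and commercial tridecane-1,13-diol F4 and comes back at compound 7. F4 is monobrominated (48% aqueous HBr, toluene, reflux) to 13-bromotridecan-1-ol F5. Displacement of the bromide in F5 by excess 2 in DMSO at rt should give 7.

3. Step 2. C-alkylation may be slow because the long-chain bromide dissolves poorly in liquid ammonia, which lets O-alkylation and elimination compete. The fallback replaces the dianion by a protected monoanion. It sets out from compounds 4 and 5 and comes back at compound 6. Compound 4 is converted (3,4-dihydro-2H-pyran, catalytic PPTS, CH2Cl2) into 2-(prop-2-yn-1-yloxy)oxane F6. Lithiation (n-BuLi, THF, −78 °C) and alkylation with 5 in THF/DMPU should give 2-(pentadec-2-yn-1-yloxy)oxane F7, racemic at the acetal carbon. Acetal cleavage (PPTS, MeOH, 50 °C) should give 6.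

**Further compounds**

F1 | step 5 | 15-bromopentadec-14-yn-1-ol | OCCCCCCCCCCCCCC#CBr
F2 | step 5 | 28-hydroxyoctacosa-12,14-diynoic acid | OC(=O)CCCCCCCCCCC#CC#CCCCCCCCCCCCCCO
F3 | step 5 | 28-hydroxyoctacosanoic acid | OC(=O)CCCCCCCCCCCCCCCCCCCCCCCCCCCO
F4 | step 3 | tridecane-1,13-diol | OCCCCCCCCCCCCCO
F5 | step 3 | 13-bromotridecan-1-ol | OCCCCCCCCCCCCCBr
F6 | step 2 | 2-(prop-2-yn-1-yloxy)oxane | C#CCOC1CCCCO1
F7 | step 2 | 2-(pentadec-2-yn-1-yloxy)oxane | CCCCCCCCCCCCC#CCOC1CCCCO1
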